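The rate constants were drawn at random within sensible limits; no experiment stands behind them.

I want to know whether Monday's or Saturday's flask ends with the longer chains, and the two differ in their charge of D.

| setting | Monday's | Saturday's |
|---|---|---|
| E | 0.051 M | 0.051 M |
| J | 0.0459 M | 0.0459 M |
| Q | 0.510 mM | 0.510 mM |
| D | 0.0255 M | 0.0120 M |
| time | 12 min | 12 min |

    E + J → E.J (k1 = 2.54 /M/s)
    J → L (k2 = 0.0252 /s)
    E + Q → E.Q (k3 = 674 /M/s)
    E + D → E.D (k4 = 6.01 /M/s)

* which of the two ends with the longer chains by the average number of monomer units in a chain (unreacted monomers counted as chains of one) ("neither" if they lie within 10%) (Monday's / Saturday's / neither)
* average number of monomer units in a chain (unreacted monomers counted as chains of one) at the end, Monday's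
* average number of monomer units in a chain (unreacted monomers counted as chains of one) at the end, Saturday's

I count turnovers of the link step, because each link joins two chains and so removes one. Q caps an end and adds no chain, so once Q has reacted and with no link made, either flask counts one chain for every two monomer ends, which gives 0.0485 M, the chain count at zero links, U, and this is also the number of units. The chain length, the usual number-average degree of polymerisation, is therefore U over U less c(E.J), and I need the curve of c(E.J).

In either flask that curve starts with a slope of 0.357 M/min. In Monday's flask it bends early, since E has a life against J and D at their charges of 0.0618 min, shorter than the 0.108 min of J. A second landmark is the crossing at c(E) = 0.00992 M, where J links and dies equally fast, and below it J goes to L faster than to links.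

For the level, suppose Q and D take their whole charges. That leaves 0.0250 M of E for links on Monday, a length of 2.06. On Saturday it leaves 0.0385 M, a length of 4.85, which I take as an upper figure, since J may die before it finds that E. My hand reckoning goes no further, but it points to Saturday's.

The forecast also says Saturday's, with 2.09 for Monday's and 2.81 for Saturday's, on the ground that “Halving D leaves more E to catch J before it dies”. Its Saturday figure lies well below my upper figure.

The flask gives Saturday's, with 2.09 for Monday's and 2.82 for Saturday's.

At 0.0650 min in Monday's flask, E goes into links 1.1 times as fast as into E.D. Monday's flask ends with 49.5% of the E charged as E.J and 49.3% as E.D. From U, Monday's 0.0253 M of links leaves 0.0232 M of chains, and Saturday's 0.0312 M leaves 0.0172 M.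

A neighbour of Monday's flask, with 0.043 M of D, has the same U. Its 35.3% of the E charged as E.J gives a length of 1.59, and the computed length is 1.59.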